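**Strategy.** Everything rests on cutting both exocyclic C–C bonds of ring B, the hexasubstituted ring of the hydroxyphthalide: C1'–C7' (lactone carbonyl) and C6'–C8' (lactol carbon). One flask forms both on an aryl O-carbamate: an anionic ortho-Fries shift moves the carbamoyl carbon from the C2' oxygen to C1', then the new amide and the C5' oxygen direct lithiation to C6' for formylation. The step exploits the C2' phenol oxygen, whose only free ortho carbon is C1' because C3' carries the methyl, and C6' as the last ring C–H. The precursor is a bis(methoxymethyl)-protected 3-methylbenzene-1,2,4-triol carbamate; its formyl amide later gives the depsidone and the lactol, fixed as a chiral acetal.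

Key step: step 4

Labels: ring B carbons are C1' (carries C7', the lactone C=O), C2' (OH), C3' (CH3), C4' (ester O), C5' (ether O), C6' (carries C8', the lactol CH); ring A is the methoxy ring.

Remark: the lactol carbon of a 3-hydroxyphthalide can epimerise by ring–chain tautomerism in protic, acidic or basic media, so it is carried as a configurationally stable mixed acetal and released last under neutral aprotic conditions; the target should be kept cold and away from acid, base and protic solvents.

**Step 1**
Reactants: 1 2,4-dihydroxy-3-methylbenzaldehyde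
Product: 2 4-formyl-3-hydroxy-2-methylphenyl N,N-diethylcarbamate
Conditions: Et2NCOCl (1.05 eq), K2CO3, MeCN, 60 °C
Reagents that add atoms: N,N-diethylcarbamoyl chloride, CCN(CC)C(Cl)=O
Why: Schotten–Baumann-type O-carbamoylation should go to the 4-OH, because the 2-OH is held in a hydrogen bond to the aldehyde and is the poorer nucleophile.

**Step 2**
Reactants: 2 4-formyl-3-hydroxy-2-methylphenyl N,N-diethylcarbamate
Product: 3 3,4-dihydroxy-2-methylphenyl N,N-diethylcarbamate
Conditions: 30% H2O2, NaOH (1 M aq.), THF, 0 °C, N2; then dilute HCl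
Reagents that add atoms: hydrogen peroxide, OO
Why: Dakin oxidation: hydroperoxide adds to the ortho-hydroxy aldehyde, aryl migration gives the aryl formate, and this is hydrolysed in situ to the catechol while the N,N-diethylcarbamate resists cold dilute base.

**Step 3**
Reactants: 3 3,4-dihydroxy-2-methylphenyl N,N-diethylcarbamate
Product: 4 3,4-bis(methoxymethoxy)-2-methylphenyl N,N-diethylcarbamate
Conditions: MOMCl (2.5 eq), i-Pr2NEt, CH2Cl2, 0 °C to rt
Reagents that add atoms: chloromethyl methyl ether, COCCl
Why: Williamson-type alkylation of both catechol oxygens gives acetal ethers that tolerate alkyllithiums and serve as ortho-directing groups.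

**Step 4**
Reactants: 4 3,4-bis(methoxymethoxy)-2-methylphenyl N,N-diethylcarbamate
Product: 6 N,N-diethyl-2-formyl-6-hydroxy-3,4-bis(methoxymethoxy)-5-methylbenzamide, via lithium 2-(diethylcarbamoyl)-4,5-bis(methoxymethoxy)-6-methylphenoxide 5 (not isolated)
Conditions: s-BuLi (1.2 eq), TMEDA, THF, −78 °C, then rt; re-cool to −78 °C, s-BuLi (2.5 eq), TMEDA; DMF, −78 °C to rt; aq. NH4Cl
Reagents that add atoms: N,N-dimethylformamide, CN(C)C=O
Why: s-BuLi/TMEDA removes the C1' proton, the only ring proton ortho to the O-carbamate (the strongest director present; C3' is blocked by CH3), and on warming the aryllithium attacks its own carbamate in a 1,3 O-to-C carbamoyl shift (anionic ortho-Fries rearrangement) to give phenoxide 5 with the C1'–C7' bond. A second charge of s-BuLi/TMEDA then deprotonates C6', the last ring C–H, which lies between the new tertiary amide and the C5' methoxymethoxy group (cooperative directed ortho-metalation), and DMF formylates it to make the C6'–C8' bond. The closest known reaction type is the tandem anionic Fries/directed ortho-metalation sequence of aryl O-carbamates. No ring is closed here: the lactone ring is closed in step 11 by 5-exo-trig attack of the aldehyde hydrate on the amide carbonyl. No stereocenter is formed, since C8' is a trigonal formyl carbon that becomes stereogenic only in step 12. The selectivity needed is regiochemical (C1' before C6', ring over lateral CH3 lithiation) and should be secured by the single free ortho position of the carbamate, by kinetic deprotonation at −78 °C and by the fact that only one ring C–H remains after the shift.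

**Step 5**
Reactants: 6 N,N-diethyl-2-formyl-6-hydroxy-3,4-bis(methoxymethoxy)-5-methylbenzamide
Product: 7 N,N-diethyl-2-formyl-3,4,6-trihydroxy-5-methylbenzamide
Conditions: TFA/CH2Cl2 (1:4), 0 °C to rt; aqueous work-up
Reagents that add atoms: none
Why: Acidolysis of the two aryl methoxymethyl acetals should be clean because ring B has no free position for Friedel–Crafts capture of the methoxymethyl cation and the tertiary amide is not hydrolysed without hot aqueous acid.

**Step 6**
Reactants: 8 1-fluoro-3-methoxy-5-methylbenzene
Product: 9 2-fluoro-6-methoxy-4-methylbenzaldehyde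
Conditions: n-BuLi, THF, −78 °C; DMF; aq. NH4Cl
Reagents that add atoms: N,N-dimethylformamide, CN(C)C=O
Why: Directed ortho-metalation removes the proton between fluorine and methoxy, the most acidic one, and the aryllithium is formylated by DMF.

**Step 7**
Reactants: 9 2-fluoro-6-methoxy-4-methylbenzaldehyde
Product: 10 3-bromo-2-fluoro-6-methoxy-4-methylbenzaldehyde
Conditions: NBS, DMF, rt
Reagents that add atoms: N-bromosuccinimide, O=C1CCC(=O)N1Br
Why: Electrophilic aromatic bromination should go para to the methoxy group, the strongest donor, at the position flanked by the small fluorine and the methyl.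

**Step 8**
Reactants: 10 3-bromo-2-fluoro-6-methoxy-4-methylbenzaldehyde
Product: 11 2-fluoro-3-formyl-4-methoxy-6-methylbenzoic acid
Conditions: Pd(OAc)2 (5 mol %), Xantphos, CO (1 atm), Et3N, H2O, DMF, 80 °C
Reagents that add atoms: carbon monoxide, [C-]#[O+]; water, O
Why: Heck-type hydroxycarbonylation: the aryl bromide adds oxidatively to zerovalent palladium formed in situ from the divalent palladium salt, CO inserts, and water cleaves the acylpalladium to the acid, the aldehyde being tolerated.

**Step 9**
Reactants: 11 2-fluoro-3-formyl-4-methoxy-6-methylbenzoic acid; 7 N,N-diethyl-2-formyl-3,4,6-trihydroxy-5-methylbenzamide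
Product: 13 4-(diethylcarbamoyl)-3-formyl-2,5-dihydroxy-6-methylphenyl 2-fluoro-3-formyl-4-methoxy-6-methylbenzoate, via 2-fluoro-3-formyl-4-methoxy-6-methylbenzoyl chloride 12 (not isolated)
Conditions: (COCl)2, cat. DMF, CH2Cl2, 0 °C to rt, evaporate; then 7, i-Pr2NEt, THF, −20 to 0 °C
Reagents that add atoms: none
Why: Acid chloride formation and phenol acylation should place the ester on the C4' oxygen, the only phenol without a hydrogen bond to an ortho carbonyl (C5' OH binds the aldehyde, C2' OH the amide), and acyl migration to the C5' oxygen is disfavoured for the same reason.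

**Step 10**
Reactants: 13 4-(diethylcarbamoyl)-3-formyl-2,5-dihydroxy-6-methylphenyl 2-fluoro-3-formyl-4-methoxy-6-methylbenzoate
Product: 14 N,N-diethyl-4,6-diformyl-8-hydroxy-3-methoxy-1,9-dimethyl-11-oxo-11H-dibenzo[b,e][1,4]dioxepine-7-carboxamide
Conditions: Cs2CO3, DMF (high dilution), 50 °C
Reagents that add atoms: none
Why: Intramolecular SNAr (addition–elimination) of the C5' phenoxide on the fluoride, activated by the ortho formyl and ortho aryl-ester groups, should close the seven-membered dioxepinone ring, while the C2' phenoxide cannot reach the fluoride.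

**Step 11**
Reactants: 14 N,N-diethyl-4,6-diformyl-8-hydroxy-3-methoxy-1,9-dimethyl-11-oxo-11H-dibenzo[b,e][1,4]dioxepine-7-carboxamide
Product: 15 stictic acid (depsidone with ring A aldehyde and the 3-hydroxyphthalide on ring B; C8' epimers interconvert)
Conditions: TsOH·H2O (2 eq), 1,4-dioxane/H2O, 80 °C
Reagents that add atoms: water, O
Why: Acid-promoted, anchimerically assisted amide cleavage: the hydrate of the C8' aldehyde attacks the neighbouring amide carbonyl and diethylamine leaves as its salt, giving the 3-hydroxyphthalide, while the hindered 2,6-disubstituted depsidone ester should resist aqueous acid.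

**Step 12**
Reactants: 15 stictic acid (C8' epimers); 16 (S)-1-phenylethanol
Product: 17 (S)-1-phenylethyl acetal of stictic acid, (R) at the acetal carbon C8'
Conditions: CSA (0.1 eq), 16 (3 eq), benzene, 4 Å molecular sieves, 50 °C; separation of the C8' epimers on silica gel or by crystallisation; the other epimer is resubjected
Reagents that add atoms: none
Why: Acid-catalysed pseudo-ester (mixed acetal) formation through the phthalidyl oxocarbenium ion is reversible, so the C8' epimers equilibrate, the (S)-1-phenylethyl group makes them separable diastereomers, and isolation of the (8'R) epimer with recycling of the other sets the stereocenter.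

**Step 13**
Reactants: 17 (S)-1-phenylethyl acetal of stictic acid, (R) at C8'
Product: 18 (S)-1-phenylethyl acetal of the ring A hydroxymethyl depsidone, (R) at C8'
Conditions: NaBH4, THF/MeOH, −40 °C; AcOH
Reagents that add atoms: none
Why: Chemoselective borohydride reduction of the aromatic aldehyde at low temperature should leave the acetal-lactone, the hindered aryl ester and the acetal stereocenter untouched.

**Step 14**
Reactants: 18 (S)-1-phenylethyl acetal of the ring A hydroxymethyl depsidone, (R) at C8'
Product: 19 target, the (R)-lactol (cryptostictic acid skeleton)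
Conditions: H2 (1 atm), 10% Pd/C, EtOAc, rt; filtration, evaporation below 20 °C
Reagents that add atoms: none
Why: Hydrogenolysis of the benzylic O–CH(CH3)Ph bond under neutral aprotic conditions should free the lactol without breaking any bond at C8', so the (R) configuration is retained, and the fully substituted ring B keeps the other benzylic C–O bonds away from the catalyst surface.

**Compound list**

1 | 2,4-dihydroxy-3-methylbenzaldehyde | O=Cc1ccc(O)c(C)c1O | starting material
2 | 4-formyl-3-hydroxy-2-methylphenyl N,N-diethylcarbamate | CCN(CC)C(=O)Oc1ccc(C=O)c(O)c1C | intermediate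
3 | 3,4-dihydroxy-2-methylphenyl N,N-diethylcarbamate | CCN(CC)C(=O)Oc1ccc(O)c(O)c1C | intermediate
4 | 3,4-bis(methoxymethoxy)-2-methylphenyl N,N-diethylcarbamate | CCN(CC)C(=O)Oc1ccc(OCOC)c(OCOC)c1C | intermediate
5 | lithium 2-(diethylcarbamoyl)-4,5-bis(methoxymethoxy)-6-methylphenoxide | CCN(CC)C(=O)c1cc(OCOC)c(OCOC)c(C)c1[O-].[Li+] | intermediate (not isolated)
6 | N,N-diethyl-2-formyl-6-hydroxy-3,4-bis(methoxymethoxy)-5-methylbenzamide | CCN(CC)C(=O)c1c(C=O)c(OCOC)c(OCOC)c(C)c1O | intermediate
7 | N,N-diethyl-2-formyl-3,4,6-trihydroxy-5-methylbenzamide | CCN(CC)C(=O)c1c(C=O)c(O)c(O)c(C)c1O | intermediate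
8 | 1-fluoro-3-methoxy-5-methylbenzene | COc1cc(C)cc(F)c1 | starting material
9 | 2-fluoro-6-methoxy-4-methylbenzaldehyde | COc1cc(C)cc(F)c1C=O | intermediate
10 | 3-bromo-2-fluoro-6-methoxy-4-methylbenzaldehyde | COc1cc(C)c(Br)c(F)c1C=O | intermediate
11 | 2-fluoro-3-formyl-4-methoxy-6-methylbenzoic acid | COc1cc(C)c(C(=O)O)c(F)c1C=O | intermediate
12 | 2-fluoro-3-formyl-4-methoxy-6-methylbenzoyl chloride | COc1cc(C)c(C(=O)Cl)c(F)c1C=O | intermediate (not isolated)
13 | 4-(diethylcarbamoyl)-3-formyl-2,5-dihydroxy-6-methylphenyl 2-fluoro-3-formyl-4-methoxy-6-methylbenzoate | CCN(CC)C(=O)c1c(C=O)c(O)c(OC(=O)c2c(C)cc(OC)c(C=O)c2F)c(C)c1O | intermediate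
14 | N,N-diethyl-4,6-diformyl-8-hydroxy-3-methoxy-1,9-dimethyl-11-oxo-11H-dibenzo[b,e][1,4]dioxepine-7-carboxamide | COc1cc(C)c2c(c1C=O)Oc1c(c(C)c(O)c(C(=O)N(CC)CC)c1C=O)OC2=O | intermediate
15 | stictic acid (C8' epimers interconvert) | COc1cc(C)c2c(c1C=O)Oc1c(c(C)c(O)c3c1C(O)OC3=O)OC2=O | intermediate
16 | (S)-1-phenylethanol | C[C@H](O)c1ccccc1 | starting material
17 | (S)-1-phenylethyl acetal of stictic acid, (R) at C8' | COc1cc(C)c2c(c1C=O)Oc1c(c(C)c(O)c3c1[C@H](O[C@@H](C)c4ccccc4)OC3=O)OC2=O | intermediate
18 | (S)-1-phenylethyl acetal of the ring A hydroxymethyl depsidone, (R) at C8' | COc1cc(C)c2c(c1CO)Oc1c(c(C)c(O)c3c1[C@H](O[C@@H](C)c4ccccc4)OC3=O)OC2=O | intermediate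
19 | target, (R)-lactol (cryptostictic acid skeleton) | COc1cc(C)c2c(c1CO)Oc1c(c(C)c(O)c3c1[C@H](O)OC3=O)OC2=O | target

**Step count.** Total: 14 steps. Longest linear sequence: 11 steps (steps 1–5, then 9–14).

**Steps most likely to fail**

Step 4. The second deprotonation may stall on the electron-rich lithium phenoxide, or lateral lithiation of the C3' methyl may intervene, so that formylation is incomplete or misplaced. The fallback makes the two C–C bonds in separate operations. It sets out from 4: s-BuLi/TMEDA (−78 °C to rt) alone should give, after quench, the salicylamide N,N-diethyl-2-hydroxy-4,5-bis(methoxymethoxy)-3-methylbenzamide F1. MOMCl/i-Pr2NEt caps the phenol as N,N-diethyl-2,4,5-tris(methoxymethoxy)-3-methylbenzamide F2. s-BuLi/TMEDA followed by DMF then gives N,N-diethyl-2-formyl-3,4,6-tris(methoxymethoxy)-5-methylbenzamide F3. TFA/CH2Cl2 removes all three acetals and the route is rejoined at 7.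

Step 10 (with the acylation of step 9). Acyl migration between the C4' and C5' oxygens, ring closure through the wrong catechol oxygen, or intermolecular substitution could give the regioisomeric depsidone or oligomers. The fallback fixes the order of bond formation with a protecting group. It sets out from 6: MgBr2·OEt2, chelated to the formyl oxygen, should remove only the C5' methoxymethyl group to give N,N-diethyl-2-formyl-3,6-dihydroxy-4-(methoxymethoxy)-5-methylbenzamide F4. Intermolecular SNAr of its C5' phenoxide on acid 11 (K2CO3, DMSO, 80 °C) gives the diaryl ether 2-[3-(diethylcarbamoyl)-2-formyl-4-hydroxy-6-(methoxymethoxy)-5-methylphenoxy]-3-formyl-4-methoxy-6-methylbenzoic acid F5. TFA/CH2Cl2 frees the C4' phenol to give the seco acid 2-[3-(diethylcarbamoyl)-2-formyl-4,6-dihydroxy-5-methylphenoxy]-3-formyl-4-methoxy-6-methylbenzoic acid F6. Mukaiyama lactonisation (2-chloro-1-methylpyridinium iodide, Et3N, high dilution) closes the seven-membered ring, which only the C4' OH can reach, and the route is rejoined at 14.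

Step 14. Hydrogenolysis may be slow at the hindered secondary benzylic acetal oxygen, or may also cleave the ring A benzylic alcohol or the benzylic C8'–O bonds, and long contact times may let the freed lactol epimerise. The fallback replaces hydrogenolysis by photolysis of a nitrobenzyl-type auxiliary. It sets out from 15: acetalisation with (S)-1-(2-nitrophenyl)ethanol under the step 12 conditions and separation of the epimers gives the (S)-1-(2-nitrophenyl)ethyl acetal of stictic acid, (R) at C8', F7. NaBH4 as in step 13 gives the corresponding ring A hydroxymethyl acetal F8. Irradiation at 365 nm in MeCN at 0 °C releases the lactol under neutral conditions and the route is rejoined at 19.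

**Further compounds**

F1 | step 4 | N,N-diethyl-2-hydroxy-4,5-bis(methoxymethoxy)-3-methylbenzamide | CCN(CC)C(=O)c1cc(OCOC)c(OCOC)c(C)c1O
F2 | step 4 | N,N-diethyl-2,4,5-tris(methoxymethoxy)-3-methylbenzamide | CCN(CC)C(=O)c1cc(OCOC)c(OCOC)c(C)c1OCOC
F3 | step 4 | N,N-diethyl-2-formyl-3,4,6-tris(methoxymethoxy)-5-methylbenzamide | CCN(CC)C(=O)c1c(C=O)c(OCOC)c(OCOC)c(C)c1OCOC
F4 | step 10 | N,N-diethyl-2-formyl-3,6-dihydroxy-4-(methoxymethoxy)-5-methylbenzamide | CCN(CC)C(=O)c1c(C=O)c(O)c(OCOC)c(C)c1O
F5 | step 10 | 2-[3-(diethylcarbamoyl)-2-formyl-4-hydroxy-6-(methoxymethoxy)-5-methylphenoxy]-3-formyl-4-methoxy-6-methylbenzoic acid | COc1cc(C)c(C(=O)O)c(Oc2c(OCOC)c(C)c(O)c(C(=O)N(CC)CC)c2C=O)c1C=O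
F6 | step 10 | 2-[3-(diethylcarbamoyl)-2-formyl-4,6-dihydroxy-5-methylphenoxy]-3-formyl-4-methoxy-6-methylbenzoic acid | COc1cc(C)c(C(=O)O)c(Oc2c(O)c(C)c(O)c(C(=O)N(CC)CC)c2C=O)c1C=O
F7 | step 14 | (S)-1-(2-nitrophenyl)ethyl acetal of stictic acid, (R) at C8' | COc1cc(C)c2c(c1C=O)Oc1c(c(C)c(O)c3c1[C@H](O[C@@H](C)c4ccccc4[N+](=O)[O-])OC3=O)OC2=O
F8 | step 14 | (S)-1-(2-nitrophenyl)ethyl acetal of the ring A hydroxymethyl depsidone, (R) at C8' | COc1cc(C)c2c(c1CO)Oc1c(c(C)c(O)c3c1[C@H](O[C@@H](C)c4ccccc4[N+](=O)[O-])OC3=O)OC2=O
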